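The constants put three clocks on this flask, so I began by setting them on one scale of time.

    substrate → intermediate (k1 = 0.64 s⁻¹, Ea1 = 77.0 kJ mol⁻¹)
    partner + intermediate → target (k2 = 1.3 L mol⁻¹ s⁻¹, Ea2 = 71.0 kJ mol⁻¹)
    target ⇌ isomer of the product (K3 = 16, k3 = 0.10 s⁻¹, Ea3 = 97.0 kJ mol⁻¹, ΔH3 = −19.0 kJ mol⁻¹)
    (constants at 70 °C)

all flasks: substrate 0.10 M; partner 1.20 equiv; time 50 s

| flask | temperature |
|---|---|
| north-west | 70 °C |
| south-west | 78 °C |

- the constants hold at 70 °C; other temperatures follow from the activation energies and enthalpies

1. which of the two there is more of at the end, north-west (target / isomer of the product)
2. which of the two there is more of at the end, south-west (target / isomer of the product)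
3. target at the end, in percent of the substrate charged, north-west
4. target at the end, in percent of the substrate charged, south-west

I reckoned north-west by hand. Let I be the intermediate, D the free partner, and κ the constant of the capture step.

The first step has a lifetime τ, the inverse of its constant:

τ = 1.56 s

The isomerisation relaxes at λ, its forward constant plus its backward constant:

λ = 0.106 s⁻¹, a time of 9.41 s

So the substrate became intermediate sooner than target and isomer of the product came to terms. From then on I treated the flask as a reservoir of intermediate, started at τ.

Each capture takes one I and one D, so their difference g stays constant. That lets the rate integrate in closed form: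

g = 0.0200 M

ρ = I/D = (starting ratio)·exp(−κg(t−τ)) = 0.237 at 50 s

I = gρ/(1−ρ)

R = 6.20%, the part of the charge still waiting as intermediate.

Near the end, the feed into target falls at μ = κ(I+D):

μ = 0.0421 s⁻¹, a time of 23.8 s

This is the longest clock, which makes capture the rate-limiting step there. Target should therefore trail the feed.

Equilibrium gives target a share 1/(1+K) of what has passed the reservoir:

share = 5.52%

The remaining feed holds target above that share by the feed rate, times K/(1+K), over λ−μ:

excess = 3.10%

My north-west target was 8.61%, with isomer of the product at 85.2%, so isomer of the product led. I took south-west no further by hand.

The forecast chose isomer of the product for north-west and isomer of the product for south-west, with target at 9.2% and 7.2%; its north-west figure stood above mine, and it too said that relaxation “lags the feed”, adding about 3.7% for that where I added 3.10%.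

North-west ended with target at 9.27% and isomer of the product at 84.5%; south-west ended with target at 7.17% and isomer of the product at 90.9%. Intermediate in north-west stood at 6.24%, against my R of 6.20%. I then put the same closed form on the neighbour flask, which is north-west read at 20 s. There ρ is 0.516, so R is 21.3%. That neighbour flask held 21.5% as intermediate at 20.0 s.

The numbers are those of an exercise; the rest is arithmetic.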